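The easy step first: we count what each second end group is spent on, in fractions of the solid first end groups charged.

    first end groups + second end groups → links (k1 = 0.659 M⁻¹ s⁻¹)
    first end groups + second end groups → rings, rate k2*[first end groups] as long as [second end groups] is above zero (k2 = 0.00137 s⁻¹)
    second end groups + links → over-reaction product (k3 = 0.905 M⁻¹ s⁻¹)
    links ⇌ isomer of the product (K4 = 0.997, k4 = 0.0151 s⁻¹)
    solid first end groups ⇌ first end groups, rate k5*(cs5 - [first end groups]) while solid is left; crystals form when [first end groups] > cs5 (cs5 = 0.052 M, k5 = 0.0286 s⁻¹)

solid first end groups 0.094 M; second end groups 0.0940 M (fed, over 8.0 s); time 10 min

- as a solid, counted per litre of solution: solid first end groups
- at the start none of the solid first end groups is in solution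
- what has only dissolved of solid first end groups counts as not reacted
- first end groups means what is dissolved; the solid is not counted in it
- the reaction counts as stopped when no species that holds the solid first end groups changes by six tenths of a point or more over the second half of the time
- run time (flask): 10 min

- at 10 min, what has stopped the reaction, if anything has (for what has run out or reacted, a solid counts together with what of it has only dissolved) (all of the solid first end groups has reacted / forward and back rates have come level / the second end groups has run out first / it is still moving)
- how much links there is at 10 min, in percent of the solid first end groups charged
- how much first end groups there is at 10 min, in percent of the solid first end groups charged

Let a be the share not yet reacted, solid and dissolved together, m the share reacted once (links, isomer of the product, rings) and o the over-reacted share, so that o = 1 − a − m. Each once-reacted unit costs one second end group and each over-reacted unit two. Link formation and over-reaction both carry the concentration of second end groups, so it cancels in their ratio, and time with it. We keep these two steps, and the ratio of their constants is 1.37: call it σ, the selectivity factor, the constant of over-reaction over that of link formation.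

In this flask we take, roughly, a as dissolved throughout, leave rings out of the rates, and take m as open to over-reaction throughout, since the half-life of links by over-reaction, with the whole charge of second end groups counted as there at once (0.14 min), is shorter than their forward half-life to the isomer (0.77 min):

dm/da = −1 + σ m/a, so m = (a − a^σ)/(σ − 1)

spent = 2(1 − a) − m

At a = 0.333 the spending is 1.03; at a = 0.5 it is 0.695. The charge of second end groups is 1.00, so interpolating gives a = 0.350, with m = 0.304. On this reckoning second end groups are the limiting reagent, and a lies below the solubility share 0.553, so we expect what is left to be dissolved. Links share m, less rings, about evenly with the isomer, as K4 is 0.997 and the relaxation half-life of that pair, 0.382 min, is short against 10 min: we expect links under 0.152, by half of the rings.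

The forecast says the second end groups has run out first, with links 12.4% and first end groups 35%, from “a rough 10-second hand march”.

The simulation gives the second end groups has run out first, with 0% left, links 12.6% and first end groups 34.4%.

Put the reading 34.4% back into the curve with σ: it gives over-reaction product 35.3%, and this flask holds 34.4%. The neighbour charged with 0.024 M of second end groups keeps 78.3% unreacted, solid included; the same curve, although solid still stands in that neighbour, gives over-reaction product 3.41%, and that neighbour holds 3.80%. Over-reaction is the main reason conversion in this flask stops at 65.6%: with that step struck out conversion stands at 98.1%.

(The rate constants were drawn at random within sensible limits; the result is computed.)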